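(All runs are simulated with constants of no real substance; noise was put on by code.)

Time is what the earlier runs lack: Sunday's and Friday's flasks stand for 3.0 d, but the readings stop at 40.0 h.

the same everywhere: substrate 0.49 M

| run | reagent | capture agent | remark | time |
|---|---|---|---|---|
| violet | 0.30 M | 9.8 mM | run made earlier |  |
| grey | 0.86 M | 9.8 mM | run made earlier |  |
| Sunday's | 0.440 M | 9.80 mM |  | 3.0 d |
| Friday's | 1.30 M | 9.80 mM |  | 3.0 d |

| run | time / h | side product / % | target / % | substrate / % | open intermediate / % | isomer of the product / % |
|---|---|---|---|---|---|---|
| violet | 3.00 | 0 | 1.9 | 86.4 | 10.4 | 0.6 |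
| violet | 4.00 | 0.4 | 1.8 | 83.9 | 13.2 | 1.2 |
| violet | 6.00 | 0 | 4.1 | 78.3 | 16.6 | 0.7 |
| violet | 10.0 | 0 | 8.9 | 69.7 | 19.7 | 2.5 |
| violet | 15.0 | 1.5 | 14.4 | 62.1 | 17.8 | 4.0 |
| violet | 25.0 | 2.3 | 22.9 | 54.1 | 14.7 | 6.9 |
| violet | 40.0 | 6.2 | 28.9 | 46.2 | 10.6 | 8.9 |
| grey | 3.00 | 0 | 3.6 | 68.3 | 28.0 | 1.8 |
| grey | 4.00 | 0 | 5.2 | 60.8 | 32.0 | 1.3 |
| grey | 6.00 | 0.5 | 10.0 | 48.9 | 38.6 | 2.7 |
| grey | 10.0 | 1.3 | 19.0 | 32.5 | 40.4 | 5.5 |
| grey | 15.0 | 3.8 | 31.2 | 21.1 | 36.2 | 8.4 |
| grey | 25.0 | 8.5 | 42.0 | 9.5 | 24.2 | 13.4 |
| grey | 40.0 | 20.5 | 45.0 | 3.6 | 14.2 | 16.2 |

(readings scatter by 0.5 percentage points)

- which of these there is most of at the end, counted by the substrate in it, Sunday's (isomer of the product / substrate / target / open intermediate / side product)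
- which of these there is most of at the end, counted by the substrate in it, Friday's (isomer of the product / substrate / target / open intermediate / side product)
- how much there is at the end of the one of these that leads, in percent of the substrate charged: Sunday's
- how much there is at the end of the one of these that leads, in percent of the substrate charged: Friday's

- candidate steps: open intermediate <-> target; target + by-product -> side product; open intermediate <-> isomer of the product; substrate + reagent -> open intermediate + by-product; open intermediate + capture agent -> trapped intermediate

Two chemists argue over Friday's flask. The first sees a feed line from substrate through open intermediate to target. At the grey run's last reading, target stands at 45.0 %, twice the side product's 20.5 %, so this chemist expects more reagent to keep target in front.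

The second looks at slopes. Over the grey run's last two readings, side product gained 12 percentage points and target 3 points, so side product is rising faster. Target is lost with by-product, and by-product equals substrate used less side product formed, which averages 0.387 M over that stretch. Dividing side product's gain per hour by mean target and mean by-product gives a drain constant 0.0475 /M/h, as a reading.

Replace the by-product curve by its mean, and target's loss to side product becomes pseudo-first-order. Target formed at one moment then keeps the fraction exp(−dose), where the dose is drain constant × mean by-product × age. If target and side product are counted as one pool of one age, side product passes target once the dose exceeds 0.693.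

I count age from a reading in each run with substrate near half: 48.9 % at 6.00 h in the grey run, taken for Friday's, and 54.1 % at 25.0 h in the violet run, taken for Sunday's. Friday's flask, with the grey mean, gets a dose of 1.21, above that line, so I expect side product in front. Sunday's reagent lies a quarter of the way from violet to grey, which gives by interpolation a mean by-product of 0.264 M and a dose of 0.591, below the line, so I expect target in front on Sunday's.

The forecast, reached by stepping forward by hand rather than by this dose, says target at 33 % on Sunday's and side product at 49 % on Friday's, where target “then drains”.

Sunday's flask gives target at 34.0 %. Friday's flask gives side product at 41.8 %, with target at 34.6 %.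

    open intermediate ⇌ target (K = 8.70, k = 0.0700 /h)
    target + by-product → side product (k = 0.0420 /M/h)
    open intermediate ⇌ isomer of the product (K = 2.70, k = 0.0180 /h)
    substrate + reagent → open intermediate + by-product (k = 0.170 /M/h)
    open intermediate + capture agent → trapped intermediate (k = 0.00680 /M/h)

Friday's by-product stands at 0.384 M after 1.50 d and 0.285 M after 3.00 d, and their mean lies below the grey value I held. With that mean the dose falls from 1.21 to 1.05, still above the line. It gives target 35.0 % of target plus side product, where the flask holds 45.2 %.

The feed view holds in a flask like Friday's with 0.12 M of substrate. By-product there stays within that charge, so with that charge as its mean and age counted over the whole 3.0 d, the reckoned dose comes to 0.411, below the line. Computed, target stands at 57.0 % and side product at 16.5 %.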